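If I book each unit of substrate, the limiting reagent, to where it ends up, the readings leave a gap, and that gap is what I reckon with.

| flask | substrate | remark | time |
|---|---|---|---|
| gamma | 13 mM | run made earlier |  |
| delta | 30 mM | run made earlier |  |
| flask | 20 mM |  | 25 min |

| run | time / min | side product / % | target / % |
|---|---|---|---|
| gamma | 2.00 | 47.5 | 1.0 |
| gamma | 5.00 | 68.2 | 0 |
| gamma | 10.0 | 73.1 | 0 |
| gamma | 15.0 | 74.0 | 0 |
| delta | 2.00 | 40.6 | 0.8 |
| delta | 5.00 | 54.4 | 0.5 |
| delta | 10.0 | 56.6 | 0 |
| delta | 15.0 | 58.1 | 0 |

(each reading ± 0.5 percentage points)

- the state of affairs at 25 min: stopped, and by what, or still going (all of the substrate has reacted / it is still moving / forward and back rates have come level)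
- the side product standing at 25 min, as a percentage of the substrate charged

- the reaction counts as stopped when no species that holds the substrate changes by six tenths of a point or more over the second half of the time

The books at the last reading of each run:

gamma: side product 74.0%, target 0%, unbooked 26.0%

delta: side product 58.1%, target 0%, unbooked 41.9%

The unbooked part is larger in delta than in gamma, and delta has the larger charge. So I book it to a way that takes substrate in pairs, whose rate goes with the square of the amount, while the way to side product takes it singly. At substrate level x, the single way then gets the share s / (s + x), where s is a fixed amount of substrate. Averaged as the level falls from the charge c to nothing, this gives: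

side product share = (s / c) · ln(1 + c / s)

Gamma's plateau, solved for s, gives 16.7 mM. I call s the crossing amount, the substrate level at which the two ways use substrate equally fast. As a check, it gives 57.3% for delta, where the reading is 58.1%, good to 0.5 percentage points.

For this flask it gives:

side product = 65.8%

Gamma's side product closes on its plateau with a half-life of about 1.37 min, and 25 min is far longer. That is 18.2 such half-lives, so, taking gamma's pace for this flask, my call is that its substrate has reacted away and that this ends it.

The forecast says forward and back rates have come level, with 66% side product: “Lower conversion at higher concentration suggests a dissociation-type equilibrium”. We agree on the amount and differ on the stop.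

    intermediate ⇌ target (K = 0.430, k = 0.0480 s⁻¹)
    intermediate ⇌ isomer of the product (K = 2.80, k = 6.70 × 10⁻⁴ s⁻¹)
    substrate → intermediate (k = 0.00790 s⁻¹)
    intermediate → side product (k = 0.170 s⁻¹)
    2 substrate → self-condensation product (k = 0.230 M⁻¹ s⁻¹)

The flask's outcome is this: all of the substrate has reacted, and it stands at 66.1% side product. At 25.0 min it holds 0% substrate, 33.7% self-condensation product and 0.187% isomer of the product, and those last two figures are the unbooked entry. A neighbouring flask, the same but charged with 80 mM, starts at 4.79 times the crossing amount, so the same line gives 36.7% side product. That neighbouring flask gives 37.1% side product and 62.8% self-condensation product, with 0% substrate left.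

Readings and results are simulated for an exercise; scatter was added.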